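The oxygens of the target's ring sit at C1 (tertiary carbinol carrying the CH2CH2O chain) and at C4 (ketone), a para, like-polarity pattern that is the oxidised form of a 4-alkylphenol. The route rests on disconnecting the C1–OH bond with dearomatisation. Iodine(III) oxidation of tyrosyl palmitate inverts the polarity of its para carbon and water bonds to it. The tertiary carbinol and the C4 carbonyl of a cross-conjugated dienone thus arise in one operation, with all six ring carbons coming from the flat arene. The precursor is simply the phenol ester, acylated first so that the side-chain oxygen cannot add to the dienone. Hydrogenation then completes the target.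

Key step: step 2

Remark: the target has no stereogenic centre (C1 carries two identical ring arms and lies on a mirror plane), so it is a single achiral compound and the route needs no enantiocontrol.

Step 1
Reactants: 1 tyrosol [4-(2-hydroxyethyl)phenol]; 2 vinyl palmitate (ethenyl hexadecanoate)
Product: 3 2-(4-hydroxyphenyl)ethyl hexadecanoate (tyrosyl palmitate)
Conditions: Novozym 435 (immobilised CAL-B), 2 (1.5 equiv), t-BuOMe, 40 °C
Reagents that add atoms: none
Why: Lipase-catalysed irreversible transesterification, in which the acyl-enzyme formed from 2 should be intercepted only by the primary aliphatic hydroxyl of 1 (CAL-B does not accept the phenol as nucleophile) while the released vinyl alcohol tautomerises to acetaldehyde and makes the acyl transfer irreversible; no stereocentre is involved.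

Step 2
Reactants: 3 2-(4-hydroxyphenyl)ethyl hexadecanoate
Product: 5 2-(1-hydroxy-4-oxocyclohexa-2,5-dien-1-yl)ethyl hexadecanoate, via aryloxyiodane 4 (not isolated)
Conditions: PhI(OAc)2 (1.1 equiv), MeCN/acetone/H2O (3:3:1), 0 °C
Reagents that add atoms: water, O
Why: Ligand exchange of the phenolic O–H at iodine(III) should give aryloxyiodane 4, and loss of iodobenzene and acetate (a two-electron oxidation) turns the normally nucleophilic para carbon into the electrophilic terminus of a phenoxenium-type species, which water captures to form the tertiary C1–O bond, proton loss leaving the C4 carbonyl of the cross-conjugated dienone. The closest known reaction type is the hypervalent-iodine oxidative dearomatisation of 4-alkylphenols to p-quinols in aqueous acetonitrile. No ring is closed and no stereocentre is created, since C1 lies on the mirror plane of the dienone. The selectivity needed is capture at the para rather than the ortho carbon and by water rather than by acetate or an internal oxygen: the para carbon carries the largest positive charge, water is present in large excess, and the side-chain oxygen is already acylated, so neither spiro-etherification nor the intramolecular oxa-Michael addition open to a free 2-hydroxyethyl quinol can occur. The dienone cannot tautomerise back to a phenol because C1 is fully substituted, and the palmitate ester should be inert to the oxidant at 0 °C.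

Step 3
Reactants: 5 2-(1-hydroxy-4-oxocyclohexa-2,5-dien-1-yl)ethyl hexadecanoate
Product: 7 2-(1-hydroxy-4-oxocyclohexyl)ethyl hexadecanoate (target), via cyclohexenone 6 (not isolated)
Conditions: H2 (1 atm), 10% Pd/C, EtOAc, rt
Reagents that add atoms: none
Why: Heterogeneous catalytic hydrogenation, in which the two electron-poor enone C=C bonds of 5 should be saturated in turn (through racemic enone 6, whose stereocentre vanishes when C1 regains two identical arms) much faster than the isolated ketone or the ester react on palladium, the neutral aprotic solvent being chosen to suppress acid-promoted loss of the tertiary hydroxyl.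

Compound list
1 | tyrosol, 4-(2-hydroxyethyl)phenol | OCCc1ccc(O)cc1 | starting material
2 | vinyl palmitate (ethenyl hexadecanoate) | CCCCCCCCCCCCCCCC(=O)OC=C | starting material
3 | 2-(4-hydroxyphenyl)ethyl hexadecanoate (tyrosyl palmitate) | CCCCCCCCCCCCCCCC(=O)OCCc1ccc(O)cc1 | intermediate
4 | acetoxy[4-(2-hexadecanoyloxyethyl)phenoxy]phenyl-λ3-iodane (aryloxyiodane, formed in the flask in step 2) | CCCCCCCCCCCCCCCC(=O)OCCc1ccc(OI(OC(C)=O)c2ccccc2)cc1 | intermediate
5 | 2-(1-hydroxy-4-oxocyclohexa-2,5-dien-1-yl)ethyl hexadecanoate (achiral p-quinol) | CCCCCCCCCCCCCCCC(=O)OCCC1(O)C=CC(=O)C=C1 | intermediate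
6 | (±)-2-(1-hydroxy-4-oxocyclohex-2-en-1-yl)ethyl hexadecanoate (racemic, formed in the flask in step 3) | CCCCCCCCCCCCCCCC(=O)OCCC1(O)CCC(=O)C=C1 | intermediate
7 | 2-(1-hydroxy-4-oxocyclohexyl)ethyl hexadecanoate (achiral) | CCCCCCCCCCCCCCCC(=O)OCCC1(O)CCC(=O)CC1 | target

Total step count: 3
Longest linear sequence: 3 steps

Steps most likely to fail

1. Step 2 (key step). What may go wrong: the oxidised phenol is diverted before water reaches the para carbon, through one-electron phenoxyl coupling and oligomerisation, or through capture by acetate or at an ortho carbon. Poor solubility of the lipophilic ester in the aqueous medium would aggravate this. Fallback, from 3 back to 5: the oxidant class and mechanism are changed to singlet oxygen, generated from Oxone and NaHCO3 in aqueous MeCN or by dye-sensitised photooxygenation under O2. Singlet oxygen adds at the para carbon of the phenol(ate) and should give the para-hydroperoxide 2-(1-hydroperoxy-4-oxocyclohexa-2,5-dien-1-yl)ethyl hexadecanoate F1. Reduction of the O–O bond with Me2S in the same flask would then give 5.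

2. Step 3. What may go wrong: hydrogenolysis of the doubly allylic tertiary C–O bond on the palladium surface, with rearomatisation back to phenol 3 instead of saturation of the ring. Fallback, from 5 back to 7: the hydroxyl is masked before reduction. Silylation of 5 (TMSCl, imidazole, CH2Cl2) should give 2-[4-oxo-1-(trimethylsilyloxy)cyclohexa-2,5-dien-1-yl]ethyl hexadecanoate F2, which offers no free hydroxyl to anchor the substrate to the metal or to leave as hydroxide. Hydrogenation of the silyl ether (H2, Pd/C, EtOAc, or homogeneous RhCl(PPh3)3 in benzene) should give 2-[4-oxo-1-(trimethylsilyloxy)cyclohexyl]ethyl hexadecanoate F3. Brief treatment with dilute aqueous HCl in THF at 0 °C would then release 7 without touching the ester.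

3. Step 1. What may go wrong: sluggish acyl transfer from the long-chain donor within the enzyme, or partial acylation of the phenol oxygen on prolonged reaction, leaving mixtures of mono- and diesters. Fallback, from 1 back to 3: selectivity is moved from the acylation to a deacylation. Exhaustive acylation of 1 with palmitoyl chloride (2.2 equiv, Et3N, cat. DMAP, CH2Cl2) should give the dipalmitate 4-[2-(hexadecanoyloxy)ethyl]phenyl hexadecanoate F4. The aryl ester, much more electrophilic than the alkyl ester and bearing a phenoxide leaving group, would then be cleaved selectively by aminolysis with pyrrolidine (1.1 equiv, CH2Cl2, 0 °C) to return 3.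

Further compounds
F1 | step 2 | 2-(1-hydroperoxy-4-oxocyclohexa-2,5-dien-1-yl)ethyl hexadecanoate | CCCCCCCCCCCCCCCC(=O)OCCC1(OO)C=CC(=O)C=C1
F2 | step 3 | 2-[4-oxo-1-(trimethylsilyloxy)cyclohexa-2,5-dien-1-yl]ethyl hexadecanoate | CCCCCCCCCCCCCCCC(=O)OCCC1(O[Si](C)(C)C)C=CC(=O)C=C1
F3 | step 3 | 2-[4-oxo-1-(trimethylsilyloxy)cyclohexyl]ethyl hexadecanoate | CCCCCCCCCCCCCCCC(=O)OCCC1(O[Si](C)(C)C)CCC(=O)CC1
F4 | step 1 | 4-[2-(hexadecanoyloxy)ethyl]phenyl hexadecanoate | CCCCCCCCCCCCCCCC(=O)OCCc1ccc(OC(=O)CCCCCCCCCCCCCCC)cc1
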